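**Plan**

- Numbering: C1 is the ketone carbon and C2–C11 are the ten methylenes. On the 2-hydroxyphenyl ring the phenolic oxygen and the benzylic carbon C11 sit on adjacent ring carbons, which is the pattern a [3,3] shift of an aryl allyl ether leaves behind.
- Retrosynthetic cuts, in order: the three O–benzyl bonds together with the C9–C10 saturation (one hydrogenation); the ring C(ortho)–C11 bond (aromatic Claisen, back to a phenyl ether on C9 with a C10=C11 vinyl group); the C1–aryl bond (aryllithium plus Weinreb amide); the O–C9 bond (Mitsunobu); the C9–C10 bond (vinyl Grignard plus aldehyde).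
- Forward: a C1–C9 ester aldehyde takes up the vinyl group, phenol is attached to the C9 oxygen, the phloroglucinol ring is joined at C1 as its tribenzyl ether, the rearrangement moves C11 onto the phenol ring, and one hydrogenation saturates the alkene and frees the three phenols. Both rings are bought and none is formed.
- Stereochemistry: the target has no stereocentre and no stereogenic alkene. The C9 centre is carried racemic and is destroyed in the rearrangement, and the E alkene formed there is hydrogenated.

Key step: step 6

Remark: methyl 9-oxononanoate and 1,3,5-tris(benzyloxy)benzene are taken as purchasable; every compound with a C9 carbinol or ether centre is racemic, which is immaterial because the target is achiral.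

**Route**

Step 1
Reactants: 1 methyl 9-oxononanoate; 2 vinylmagnesium bromide
Product: 3 methyl 9-hydroxyundec-10-enoate (racemic)
Conditions: CH2=CHMgBr (1.05 equiv), THF, −78 °C; sat. aq. NH4Cl
Reagents that add atoms: none
Why: Grignard 1,2-addition is chemoselective because at −78 °C the aldehyde reacts far faster than the methyl ester; the new C9 carbinol centre is formed racemic and is erased in step 6.

Step 2
Reactants: 3 methyl 9-hydroxyundec-10-enoate; 4 phenol
Product: 5 methyl 9-phenoxyundec-10-enoate (racemic)
Conditions: PPh3, DIAD, THF, 0 °C → rt
Reagents that add atoms: none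
Why: Mitsunobu etherification, in which phenol is acidic enough to protonate the phosphine–azodicarboxylate betaine and the phenoxide displaces the oxyphosphonium group at C9 by SN2 (inversion is irrelevant on racemic material), a standard way to aryl ethers of alk-1-en-3-ols.

Step 3
Reactants: 5 methyl 9-phenoxyundec-10-enoate
Product: 6 N-methoxy-N-methyl-9-phenoxyundec-10-enamide (racemic)
Conditions: MeNH(OMe)·HCl, iPrMgCl, THF, −20 → 0 °C; sat. aq. NH4Cl
Reagents that add atoms: N,O-dimethylhydroxylamine hydrochloride, CNOC.Cl
Why: Weinreb amide formation by aminolysis of the methyl ester with the chloromagnesium amide made in the flask, under which the allylic aryl ether and the alkene are inert.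

Step 4
Reactants: 7 1,3,5-tris(benzyloxy)benzene
Product: 8 2-bromo-1,3,5-tris(benzyloxy)benzene
Conditions: NBS (1.0 equiv), CH2Cl2, −78 °C → rt
Reagents that add atoms: N-bromosuccinimide, O=C1CCC(=O)N1Br
Why: Electrophilic aromatic bromination of a ring whose three equivalent free positions are each activated by three alkoxy groups, stopped at the monobromide by one equivalent of NBS at low temperature.

Step 5
Reactants: 6 N-methoxy-N-methyl-9-phenoxyundec-10-enamide; 8 2-bromo-1,3,5-tris(benzyloxy)benzene
Product: 11 racemic 9-phenoxy-1-[2,4,6-tris(benzyloxy)phenyl]undec-10-en-1-one, via 2,4,6-tris(benzyloxy)phenyllithium 9 (not isolated), via chelated lithium hemiaminal adduct 10 (not isolated)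
Conditions: 8, n-BuLi, THF, −78 °C; then 6, −78 → 0 °C; sat. aq. NH4Cl
Reagents that add atoms: none
Why: Bromine–lithium exchange followed by Weinreb ketone synthesis, in which the aryllithium adds once to give an N,O-chelated tetrahedral adduct that survives until work-up and so cannot over-add.

Step 6
Reactants: 11 racemic 9-phenoxy-1-[2,4,6-tris(benzyloxy)phenyl]undec-10-en-1-one
Product: 13 (E)-11-(2-hydroxyphenyl)-1-[2,4,6-tris(benzyloxy)phenyl]undec-9-en-1-one, via 6-alkenylcyclohexa-2,4-dienone 12 (not isolated)
Conditions: PhNEt2, 190 °C, argon, sealed tube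
Reagents that add atoms: none
Why: The aryl 1-alkylallyl ether should undergo a concerted suprafacial [3,3]-sigmatropic shift through a chair-like six-membered transition state, in which an ortho carbon of the phenoxy ring bonds to the vinyl terminus C11 while the O–C9 bond breaks, and the resulting dienone 12 tautomerises irreversibly to the phenol. The closest known reaction type is the thermal aromatic Claisen rearrangement of aryl ethers of secondary allylic alcohols to ortho-(alk-2-enyl)phenols in N,N-diethylaniline. No ring is closed and no stereocentre is created: C9 becomes an alkene carbon, and because the chain on C9 prefers the pseudo-equatorial position the new C9=C10 bond should be E, a geometry that step 7 removes in any case. The step needs ortho delivery and attachment through the unsubstituted terminus C11 (not through C9); both follow from the allyl inversion built into the mechanism, from oxygen sitting on the secondary carbon C9, and from the two free, equivalent ortho positions of the unsubstituted phenoxy ring. The basic solvent buffers the phenol formed and so should suppress acid-promoted ionisation of the ether and cyclisation of the product to a dihydrobenzofuran, while the benzyl ethers and the hindered ketone are thermally inert at this temperature. The abnormal Claisen pathway is degenerate here because C11 carries no alkyl substituent.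

Step 7
Reactants: 13 (E)-11-(2-hydroxyphenyl)-1-[2,4,6-tris(benzyloxy)phenyl]undec-9-en-1-one
Product: 14 11-(2-hydroxyphenyl)-1-(2,4,6-trihydroxyphenyl)undecan-1-one (target)
Conditions: H2 (1 atm), 10% Pd/C, EtOAc/MeOH, rt
Reagents that add atoms: none
Why: Heterogeneous catalytic hydrogenation and hydrogenolysis over Pd/C should saturate the disubstituted alkene and cleave the three benzyl aryl ethers in one operation, while the 2,4,6-trihydroxyaryl ketone, a hydrogen-bonded vinylogous acid, resists reduction at one atmosphere and room temperature.

**Compound list**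

1 | methyl 9-oxononanoate | COC(=O)CCCCCCCC=O | starting material
2 | vinylmagnesium bromide | C=C[Mg]Br | starting material
3 | methyl 9-hydroxyundec-10-enoate (racemic) | COC(=O)CCCCCCCC(O)C=C | intermediate
4 | phenol | Oc1ccccc1 | starting material
5 | methyl 9-phenoxyundec-10-enoate (racemic) | COC(=O)CCCCCCCC(C=C)Oc1ccccc1 | intermediate
6 | N-methoxy-N-methyl-9-phenoxyundec-10-enamide (racemic) | CON(C)C(=O)CCCCCCCC(C=C)Oc1ccccc1 | intermediate
7 | 1,3,5-tris(benzyloxy)benzene | c1ccc(COc2cc(OCc3ccccc3)cc(OCc3ccccc3)c2)cc1 | starting material
8 | 2-bromo-1,3,5-tris(benzyloxy)benzene | Brc1c(OCc2ccccc2)cc(OCc2ccccc2)cc1OCc1ccccc1 | intermediate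
9 | 2,4,6-tris(benzyloxy)phenyllithium | [Li]c1c(OCc2ccccc2)cc(OCc2ccccc2)cc1OCc1ccccc1 | intermediate (not isolated)
10 | lithium 1-[methoxy(methyl)amino]-9-phenoxy-1-[2,4,6-tris(benzyloxy)phenyl]undec-10-en-1-olate (racemic, diastereomer mixture) | [Li]OC(CCCCCCCC(C=C)Oc1ccccc1)(N(C)OC)c1c(OCc2ccccc2)cc(OCc2ccccc2)cc1OCc1ccccc1 | intermediate (not isolated)
11 | 9-phenoxy-1-[2,4,6-tris(benzyloxy)phenyl]undec-10-en-1-one (racemic) | O=C(CCCCCCCC(C=C)Oc1ccccc1)c1c(OCc2ccccc2)cc(OCc2ccccc2)cc1OCc1ccccc1 | intermediate
12 | 6-{(E)-11-oxo-11-[2,4,6-tris(benzyloxy)phenyl]undec-2-en-1-yl}cyclohexa-2,4-dien-1-one (racemic) | O=C1C=CC=CC1C/C=C/CCCCCCCC(=O)c1c(OCc2ccccc2)cc(OCc2ccccc2)cc1OCc1ccccc1 | intermediate (not isolated)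
13 | (E)-11-(2-hydroxyphenyl)-1-[2,4,6-tris(benzyloxy)phenyl]undec-9-en-1-one | O=C(CCCCCCC/C=C/Cc1ccccc1O)c1c(OCc2ccccc2)cc(OCc2ccccc2)cc1OCc1ccccc1 | intermediate
14 | 11-(2-hydroxyphenyl)-1-(2,4,6-trihydroxyphenyl)undecan-1-one | O=C(CCCCCCCCCCc1ccccc1O)c1c(O)cc(O)cc1O | target

**Summary**

Total step count: 7. Longest linear sequence: 6 (steps 1, 2, 3, 5, 6, 7); step 4 is a one-step side branch.

**Steps most likely to fail**

Step 6. At 190 °C the ether may lose phenol by elimination to a 1,3-diene, or conversion may stall before the rearrangement is complete. The fallback makes the same ring-to-C11 connection by olefin cross-metathesis with a ready-made ortho-allylphenol. It sets out from bromide 8. Commercial methyl dec-9-enoate is converted with MeNH(OMe)·HCl and iPrMgCl into N-methoxy-N-methyldec-9-enamide F1. Bromine–lithium exchange on 8 gives aryllithium 9, which is added to F1 to give, through lithium 1-[methoxy(methyl)amino]-1-[2,4,6-tris(benzyloxy)phenyl]dec-9-en-1-olate F2, the ketone 1-[2,4,6-tris(benzyloxy)phenyl]dec-9-en-1-one F3 after aqueous NH4Cl. Cross-metathesis of F3 with excess commercial 2-allylphenol, using the second-generation Grubbs catalyst (H2IMes)(PCy3)Cl2Ru=CHPh in CH2Cl2 at 40 °C with loss of ethylene, should give the E alkene under the thermodynamic control typical of this catalyst. The route is rejoined at compound 13 and step 7 follows unchanged.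

Step 2. The phenoxide may attack the alkene terminus (SN2′) to give the linear primary ether, which would rearrange to the wrong, branched phenol in step 6; the activated secondary alcohol may also eliminate. The fallback replaces the Mitsunobu reaction by a regioretentive metal-catalysed allylic substitution. It sets out from alcohol 3. Methyl chloroformate and pyridine in CH2Cl2 give methyl 9-[(methoxycarbonyl)oxy]undec-10-enoate F4. Phenol 4 is deprotonated with NaH in THF to sodium phenoxide F5. F4 and F5 are then combined with catalytic RhCl(PPh3)3 modified by P(OMe)3 in THF at 0 °C → rt. This rhodium-catalysed allylic etherification proceeds through an enyl intermediate that keeps the oxygen on the secondary carbon, and it rejoins the route at compound 5.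

Step 5. The hindered aryllithium may act as a base instead of a nucleophile, enolising the amide or inducing loss of formaldehyde from the N–OMe group, so that addition stays incomplete. The fallback adds the same nucleophile to a far more electrophilic aldehyde and oxidises afterwards. It sets out from Weinreb amide 6. Reduction with i-Bu2AlH in THF at −78 °C gives 9-phenoxyundec-10-enal F6. Aryllithium 9, made from bromide 8 as in step 5, is added at −78 °C to give, after aqueous work-up, 9-phenoxy-1-[2,4,6-tris(benzyloxy)phenyl]undec-10-en-1-ol F7 as an inconsequential diastereomer mixture. Oxidation with Dess–Martin periodinane in CH2Cl2 rejoins the route at compound 11.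

Further compounds

F1 | step 6 | N-methoxy-N-methyldec-9-enamide | CON(C)C(=O)CCCCCCCC=C
F2 | step 6 | lithium 1-[methoxy(methyl)amino]-1-[2,4,6-tris(benzyloxy)phenyl]dec-9-en-1-olate | [Li]OC(CCCCCCCC=C)(N(C)OC)c1c(OCc2ccccc2)cc(OCc2ccccc2)cc1OCc1ccccc1
F3 | step 6 | 1-[2,4,6-tris(benzyloxy)phenyl]dec-9-en-1-one | C=CCCCCCCCC(=O)c1c(OCc2ccccc2)cc(OCc2ccccc2)cc1OCc1ccccc1
F4 | step 2 | methyl 9-[(methoxycarbonyl)oxy]undec-10-enoate | COC(=O)CCCCCCCC(C=C)OC(=O)OC
F5 | step 2 | sodium phenoxide | [Na+].[O-]c1ccccc1
F6 | step 5 | 9-phenoxyundec-10-enal | O=CCCCCCCCC(C=C)Oc1ccccc1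
F7 | step 5 | 9-phenoxy-1-[2,4,6-tris(benzyloxy)phenyl]undec-10-en-1-ol | OC(CCCCCCCC(C=C)Oc1ccccc1)c1c(OCc2ccccc2)cc(OCc2ccccc2)cc1OCc1ccccc1
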